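(The readings come from a simulation with constants of no real substance, and the scatter is random.)

The constants are hidden from you, but the runs turn them into a time: the amber run already stands at 75.0% after 6.00 min, and this flask is the violet run carried on to the options below.

| flask | starting material | reagent | remark | time |
|---|---|---|---|---|
| violet | 20 mM | 0.50 equiv | the very flask that is asked about, followed so far |  |
| amber | 20 mM | 1 equiv | run made earlier |  |
| flask | 20 mM | 0.500 equiv |  | 30 h |

violet run (percent of the starting material charged)

| time / h | target / % |
|---|---|
| 2.50 | 49.5 |
| 5.00 | 50.0 |
| 8.00 | 49.7 |
| 15.0 | 50.6 |
| 30.0 | 49.9 |

amber run (percent of the starting material charged)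

| time / min | target / % |
|---|---|
| 6.00 | 75.0 |
| 20.0 | 95.6 |
| 30.0 | 96.0 |
| 50.0 | 98.9 |
| 80.0 | 98.6 |

(each reading ± 0.5 percentage points)

- larch: at 30 h add reagent, 50.0% of the amount charged, then wait 2.5 d
- cedar: change nothing and wait 2.5 d more
- alder: at 30 h add starting material, 50.0% of the amount charged, then wait 2.5 d
- maple: at 30 h take out 90% of the target then present, then wait 2.5 d

- removed target is counted in
- steps thought possible: starting material + reagent + by-product -> target + 2 by-product; starting material + reagent -> target + by-product
- additions bring no volume worth counting

* target, in percent of the starting material first charged, at 30 h
* the option that brings most further target ("none" if no option brings more than 2 percentage points) (larch / cedar / alder / maple / none)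
* target present, with what was taken out counted in, in percent of the starting material first charged, after larch
* target present, with what was taken out counted in, in percent of the starting material first charged, after maple

- Both listed steps spend one reagent for each target, so here 50.0% is the reagent ceiling, the reagent charged so far as a percent of the starting material first charged; at 0.500 equiv, under one equivalent, reagent is the limiting reagent.
- Fast extreme: if reaction takes no time, this flask stands at its ceiling at once.
- Slow extreme: if reaction takes far longer than 30 h, this flask still stands well below its ceiling at 30 h.
- The violet readings put this flask at the fast end: 49.5% at 2.50 h and 49.9% at 30.0 h, flat within the scatter of 0.5 percentage points.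
- So I reckon 50.0% for now. Cedar, alder and maple bring no reagent, so their ceiling stays 50.0%.
- Larch adds 50.0% of the reagent charged, not of the starting material, so the total is 0.750 equiv and the ceiling becomes 75.0%. That is a gain of 25 points, and the wait of 2.5 d is long against the 2.50 h by which the violet run read flat.
- The forecast gives 50%, larch as best, 99% after larch and 50% after maple, on the ground that “fresh reagent brings the total to 1 equiv”. My reckoning parts from it on larch, with 75.0%.

    starting material + reagent + by-product → target + 2 by-product (k = 3100 M⁻² min⁻¹)
    starting material + reagent → target + by-product (k = 1.50 M⁻¹ min⁻¹)

The flask gives 50.0% at 30 h and 50.0% after maple, and larch is best, reaching 75.0% against the forecast's 99%. At 30.0 h, 0% of the charged reagent stands free beside 50.0% of the charged starting material. The reagent ceiling, raised from 50.0% to 75.0% by larch, is where that option stops. A neighbour charged with 0.300 equiv of reagent has a ceiling of 30.0%, and that flask gives 30.0%, with 70% of its starting material still free.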